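**Assumptions**
- Eriodictyol is used as a racemic or C2-labile commercial flavanone, so its C2 plays no stereochemical role.
- In step 4, C-8 attack is assumed to be favoured over C-6 (at least 2:1). The diastereomers and the C-6 regioisomer are assumed separable by HPLC at the benzylated stage.

## Retrosynthetic overview
1. Removal of six benzyl groups by hydrogenolysis gives the hexa-O-benzyl biflavanone **8**.
2. The key disconnection is C3''–C8, a photoredox homolytic aromatic substitution. It joins the nucleophilic C-8 of tri-O-benzyl-(+)-taxifolin **3** (C2 and C3 of the taxifolin unit come from the chiral pool) to the C3 radical of the 3-bromoflavanone **7** derived from eriodictyol.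
3. Both chromanone rings are bought already formed, so no ring is constructed. The sequence is protect, brominate, couple, deprotect.
4. C3 of the new flavanone unit is set trans to its 2-aryl group by radical capture anti to that group. C2 of that unit is fixed by isolating the correct diastereomer against the taxifolin unit.

## Route

**Step 1**
Reactants: **1** (+)-taxifolin, (2R,3R)-dihydroquercetin; **2** benzyl bromide
Product: **3** 7,3',4'-tri-O-benzyl-(+)-taxifolin
Conditions: BnBr (3.3 equiv), K2CO3 (3.5 equiv), DMF, 0 °C to rt, 12 h, Ar
Reagents that add atoms: benzyl bromide, BrCc1ccccc1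
Why: Williamson etherification occurs at the acidic 7-OH and the catechol OHs, while the chelated 5-OH and the aliphatic 3-OH are untouched and C2/C3 are not disturbed under mild base.

**Step 2**
Reactants: **4** (±)-eriodictyol; **2** benzyl bromide
Product: **5** (±)-7,3',4'-tri-O-benzyleriodictyol
Conditions: BnBr (3.3 equiv), K2CO3 (3.5 equiv), acetone, reflux, 8 h, Ar
Reagents that add atoms: benzyl bromide, BrCc1ccccc1
Why: Williamson etherification with the chelated 5-OH left free, using the same selectivity logic as step 1; C2 is immaterial here.

**Step 3**
Reactants: **5**; **6** copper(II) bromide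
Product: **7** (±)-trans-3-bromo-7,3',4'-tri-O-benzyleriodictyol
Conditions: CuBr2 (2.2 equiv), EtOAc/CHCl3 1:1, reflux, 3 h; used immediately, kept cold
Reagents that add atoms: copper(II) bromide, Br[Cu]Br
Why: CuBr2 α-bromination of the ketone, in the King–Ostrom manner, gives the 3-bromoflavanone, and the C3 configuration is irrelevant because the next step goes through a planar radical.

**Step 4**
Reactants: **3** (1.0 equiv); **7** (2.0 equiv)
Product: **8** hexa-O-benzyl manniflavanone (2R,3R unit linked through C-8 to the C3 of the (2R,3S) flavanone unit)
Conditions: fac-Ir(ppy)3 (1 mol%), NaHCO3 (2.5 equiv), MeCN/DMA 4:1 (0.05 M), 450 nm blue LEDs, 25 °C, 24 h, Ar; then HPLC to remove the (2S,3R)-epimer at the new unit and any C-6 isomer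
Reagents that add atoms: none
Why: Proposed new method: excited Ir(III) reduces the C–Br bond of 7 to give a planar, electrophilic secondary α-keto chromanone radical, which adds to the electron-rich C-8 of 3 (meta to the carbonyl, flanked by the tied-back ring O, hence less hindered than C-6); oxidation by Ir(IV) and loss of H+ rearomatize the ring. The closest known reaction is photoredox homolytic C–H alkylation of electron-rich arenes with α-bromo carbonyls, which has not been shown on a flavanone C-3 radical and a polyoxygenated flavanone A-ring. The arene is captured anti to the C2 aryl, which sets 2,3-trans. The two enantiomeric radicals from racemic 7 give products that are diastereomers relative to the fixed (2R,3R) taxifolin unit, and the (2R,3S) diastereomer matching the target is isolated.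

**Step 5**
Reactants: **8**
Product: **9** manniflavanone
Conditions: H2 (1 atm), Pd(OH)2/C (20 wt%), THF/MeOH 1:1, rt, 6 h
Reagents that add atoms: none
Why: Hydrogenolysis cleaves all six benzyl ethers under neutral conditions, leaving the ketones, the C–O ring bonds and all four stereocentres untouched.

## Compound list
1 | (+)-taxifolin, (2R,3R) | O=C1c2c(O)cc(O)cc2O[C@H](c2ccc(O)c(O)c2)[C@H]1O | starting material
2 | benzyl bromide | BrCc1ccccc1 | starting material (reagent)
3 | 7,3',4'-tri-O-benzyl-(+)-taxifolin | O=C1c2c(O)cc(OCc3ccccc3)cc2O[C@H](c2ccc(OCc3ccccc3)c(OCc3ccccc3)c2)[C@H]1O | intermediate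
4 | (±)-eriodictyol | O=C1CC(c2ccc(O)c(O)c2)Oc2cc(O)cc(O)c12 | starting material
5 | (±)-7,3',4'-tri-O-benzyleriodictyol | O=C1CC(c2ccc(OCc3ccccc3)c(OCc3ccccc3)c2)Oc2cc(OCc3ccccc3)cc(O)c12 | intermediate
6 | copper(II) bromide | Br[Cu]Br | starting material (reagent)
7 | (±)-trans-3-bromo-7,3',4'-tri-O-benzyleriodictyol (C3 irrelevant) | O=C1C(Br)C(c2ccc(OCc3ccccc3)c(OCc3ccccc3)c2)Oc2cc(OCc3ccccc3)cc(O)c12 | intermediate
8 | hexa-O-benzyl manniflavanone | O=C1c2c(O)cc(OCc3ccccc3)c([C@@H]3C(=O)c4c(O)cc(OCc5ccccc5)cc4O[C@H]3c3ccc(OCc4ccccc4)c(OCc4ccccc4)c3)c2O[C@H](c2ccc(OCc3ccccc3)c(OCc3ccccc3)c2)[C@H]1O | intermediate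
9 | manniflavanone | O=C1c2c(O)cc(O)c([C@@H]3C(=O)c4c(O)cc(O)cc4O[C@H]3c3ccc(O)c(O)c3)c2O[C@H](c2ccc(O)c(O)c2)[C@H]1O | target

## Totals
Total steps: 5. Longest linear sequence: 4 (eriodictyol → 5 → 7 → 8 → 9).

## Three steps most likely to fail
1. **Step 4 (proposed new step).** Failure modes are dehydrobromination of 7 to the flavone, C-6 versus C-8 selectivity, and a low diastereomer ratio at the new flavanone unit.
   - Fallback (known chemistry): Suzuki–Miyaura coupling of an 8-boryl derivative of 3 (made from 8-iodo-3) with a 3-iodoflavone (achiral B unit). Then reduce C2=C3 and equilibrate to the 2,3-trans flavanone with mild base, and separate the diastereomers.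
2. **Step 3.** The 3-bromoflavanone is unstable, and CuBr2 may brominate the dibenzyloxyaryl ring.
   - Fallback: replace the bromide with an α-acyloxy ketone radical precursor, the 3-O-acetate of racemic tri-O-benzyl dihydroflavonol (from Algar–Flynn–Oyamada oxidation of the chalcone). Generate the C3 radical by photoreductive fragmentation of the α-acyloxy ketone under the same blue-light conditions.
3. **Step 5.** Removing six benzyl groups over Pd can poison the catalyst, or over-reduce or cleave the C-ring.
   - Fallback: redo steps 1–2 with MOM ethers instead of benzyl ethers and remove them at the end with HCl/MeOH at rt. This avoids any Pd/H2 step.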